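**Plan**

- Retrosynthesis: ring D is cut first at C8–C15 (palladium-mediated oxidative cyclization of the lactone silyl ketene acetal onto a C13 isopropenyl group), then C13–C16 (isopropenyl addition to a C13 ketone), C9–C11 (ring C, radical cyclization), C8–C14 (lactone alkylation), C7–O/C9–C10 (lactonisation, Michael addition) and C5–C6 (vinyl conjugate addition).
- Feature used: C8 is the α-carbon of the C7 lactone (ring B) and lies 1,3 to C13 across C14 in ring C, so its ketene acetal can reach an isopropenyl group on C13 and close the five-membered ring D together with the C8 quaternary centre.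
- Forward order: ring A (desymmetrised 4,4-dimethylcyclohexadienone, whose surviving enone is the C1 ketone/C2=C3 of the target), then spiro lactone ring B, ring C, ring D, then C15 oxidation, C16=C17 reduction and desilylation.
- Stereochemistry: C5 from the catalyst (rhodium/(R)-BINAP); C10 from C5 (Michael addition anti to the C6 arm); C9 from C10 (radical attack anti to the C5 side of the spiro centre); C13 from the ring C conformation (equatorial attack); C8 from C13 (bridging); C16 from exo-face protonation.
- Ring A needs no carbonyl protection: once C10 is quaternary the enone has no enolisable hydrogen, so the lactone is the only carbonyl that can form a ketene acetal.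

Key step: step 18

Remark: locants follow kaurane numbering (C1–C20); compounds 23–26 are written as the cis-fused C8 epimer expected from step 13, and either C8 epimer would converge at 27.

**Route**

Step 1
Reactants: 1 4,4-dimethylcyclohex-2-en-1-one
Product: 2 4,4-dimethylcyclohexa-2,5-dien-1-one
Conditions: DDQ, TsOH (cat.), 1,4-dioxane, reflux
Reagents that add atoms: none
Why: DDQ dehydrogenation can only introduce the second double bond between C5 and C6 of the enone (C4 is quaternary and the other α-carbon is vinylic), giving the cross-conjugated dienone whose two enone arms are homotopic.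

Step 2
Reactants: 2 4,4-dimethylcyclohexa-2,5-dien-1-one
Product: 3 (R)-5-ethenyl-4,4-dimethylcyclohex-2-en-1-one
Conditions: potassium vinyltrifluoroborate (1.1 equiv), [Rh(cod)2]BF4 (3 mol %), (R)-BINAP (3.3 mol %), toluene/H2O (20:1), 100 °C
Reagents that add atoms: potassium vinyltrifluoroborate, C=C[B-](F)(F)F.[K+]
Why: Rhodium-catalysed asymmetric 1,4-addition of the vinylborate (Hayashi–Miyaura reaction) to one of the two homotopic enone arms should set C5, (R)-BINAP being the ligand enantiomer expected to give (R)-3 by analogy with the (S)-BINAP/(S)-3-substituted cyclohexanone correlation, while the untouched arm remains as the ring A enone of the target.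

Step 3
Reactants: 3 (R)-5-ethenyl-4,4-dimethylcyclohex-2-en-1-one
Product: 6 (S)-5-(hydroxymethyl)-4,4-dimethylcyclohex-2-en-1-one, via ozonide 4 (not isolated), via aldehyde 5 (not isolated)
Conditions: O3, CH2Cl2, −78 °C (to first persistent excess); PPh3, −78 °C → rt; evaporate; NaBH4, EtOH/CH2Cl2 (3:7), −78 °C
Reagents that add atoms: ozone, [O-][O+]=O
Why: Ozonolysis cleaves the electron-rich vinyl group far faster than the electron-poor and hindered enone C=C, and NaBH4 at −78 °C reduces the resulting aldehyde chemoselectively in the presence of the conjugated ketone, so the vinyl group becomes the C6 hydroxymethyl arm with C5 untouched.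

Step 4
Reactants: 6 (S)-5-(hydroxymethyl)-4,4-dimethylcyclohex-2-en-1-one
Product: 7 (S)-5-{[tert-butyl(dimethyl)silyl]oxymethyl}-4,4-dimethylcyclohex-2-en-1-one
Conditions: TBSCl, imidazole, DMF, rt
Reagents that add atoms: tert-butyldimethylsilyl chloride, CC(C)(C)[Si](C)(C)Cl
Why: Silyl ether protection of the primary alcohol (imidazole-promoted silylation) keeps C6–OH out of the enolate, radical and organometallic steps that follow.

Step 5
Reactants: 7 (S)-5-{[tert-butyl(dimethyl)silyl]oxymethyl}-4,4-dimethylcyclohex-2-en-1-one
Product: 8 (5R,6Z)-5-{[tert-butyl(dimethyl)silyl]oxymethyl}-6-(hydroxymethylidene)-4,4-dimethylcyclohex-2-en-1-one (enol form of the C10 formyl ketone)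
Conditions: NaH, HCO2Et, EtOH (cat.), THF, 0 °C → rt; aq. HCl work-up
Reagents that add atoms: ethyl formate, CCOC=O
Why: Crossed Claisen condensation with ethyl formate can only take place at C10, the single enolisable position of the enone, and is driven by formation of the chelated hydroxymethylidene enolate.

Step 6
Reactants: 8 (5R,6Z)-5-{[tert-butyl(dimethyl)silyl]oxymethyl}-6-(hydroxymethylidene)-4,4-dimethylcyclohex-2-en-1-one
Product: 9 methyl 3-[(1S,6R)-6-{[tert-butyl(dimethyl)silyl]oxymethyl}-1-formyl-5,5-dimethyl-2-oxocyclohex-3-en-1-yl]propanoate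
Conditions: methyl acrylate (2 equiv), DBU (0.2 equiv), MeCN, rt → 40 °C
Reagents that add atoms: methyl acrylate, C=CC(=O)OC
Why: Base-catalysed Michael addition of the doubly stabilised C10 anion to methyl acrylate builds the quaternary centre, the acrylate approaching the planar anion on the face opposite the adjacent C5 silyloxymethyl group so that the C9 chain ends up trans and the formyl carbon C20 cis to C6 (1,2-induction).

Step 7
Reactants: 9 methyl 3-[(1S,6R)-6-{[tert-butyl(dimethyl)silyl]oxymethyl}-1-formyl-5,5-dimethyl-2-oxocyclohex-3-en-1-yl]propanoate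
Product: 11 spirolactone (6S,11R)-11-{[tert-butyl(dimethyl)silyl]oxymethyl}-10,10-dimethyl-2-oxaspiro[5.5]undec-8-ene-3,7-dione, via hydroxy ester 10 (not isolated)
Conditions: NaBH4, MeOH/CH2Cl2 (1:1), −78 °C; AcOH; then PPTS (cat.), benzene, 50 °C
Reagents that add atoms: none
Why: Chemoselective hydride reduction of the aldehyde (the hindered conjugated ketone and the ester are left at −78 °C) followed by acid-catalysed lactonisation of the C20 alcohol onto the C7 ester closes the six-membered lactone (ring B) and removes the risk of retro-aldol loss of C20.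

Step 8
Reactants: 12 dimethyl itaconate (dimethyl 2-methylidenebutanedioate)
Product: 13 2-methylidenebutane-1,4-diol
Conditions: i-Bu2AlH (4.5 equiv), CH2Cl2, −78 → 0 °C; aq. potassium sodium tartrate
Reagents that add atoms: none
Why: i-Bu2AlH reduces both ester groups by 1,2-hydride addition without conjugate reduction of the 1,1-disubstituted alkene, a standard route to the methylidene diol.

Step 9
Reactants: 13 2-methylidenebutane-1,4-diol
Product: 14 4-bromo-2-(bromomethyl)but-1-ene
Conditions: CBr4, PPh3, CH2Cl2, 0 °C
Reagents that add atoms: carbon tetrabromide, BrC(Br)(Br)Br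
Why: The Appel reaction replaces both primary hydroxyl groups by bromide under neutral conditions and gives a dibromide whose allylic C–Br bond is far more reactive in SN2 than the homoallylic one.

Step 10
Reactants: 11 spirolactone (6S,11R)-11-{[tert-butyl(dimethyl)silyl]oxymethyl}-10,10-dimethyl-2-oxaspiro[5.5]undec-8-ene-3,7-dione; 14 4-bromo-2-(bromomethyl)but-1-ene
Product: 15 (6S,11R)-4-(4-bromo-2-methylidenebutyl)-11-{[tert-butyl(dimethyl)silyl]oxymethyl}-10,10-dimethyl-2-oxaspiro[5.5]undec-8-ene-3,7-dione (C8 epimers; spiro position 4 is C8)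
Conditions: LiN(iPr)2 (1.05 equiv), THF, −78 °C; 14 (1.5 equiv), DMPU, −78 → −40 °C
Reagents that add atoms: none
Why: SN2 alkylation of the lithium lactone enolate occurs selectively at the allylic bromide of 14 and the configuration formed at C8 is irrelevant because C8 becomes trigonal in steps 12 and 17, while intramolecular Michael addition of the enolate to C3 of the ring A enone is geometrically excluded by the spiro lactone ring.

Step 11
Reactants: 15 (6S,11R)-4-(4-bromo-2-methylidenebutyl)-11-{[tert-butyl(dimethyl)silyl]oxymethyl}-10,10-dimethyl-2-oxaspiro[5.5]undec-8-ene-3,7-dione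
Product: 18 (6S,11R)-4-{[2-(2-bromoethyl)-1,3-dioxolan-2-yl]methyl}-11-{[tert-butyl(dimethyl)silyl]oxymethyl}-10,10-dimethyl-2-oxaspiro[5.5]undec-8-ene-3,7-dione (C8 epimers), via ozonide 16 (not isolated), via bromo ketone 17 (not isolated)
Conditions: O3, CH2Cl2, −78 °C; PPh3, −78 °C → rt; evaporate; (Me3SiOCH2)2, Me3SiOTf (cat.), CH2Cl2, −78 → −20 °C; pyridine quench
Reagents that add atoms: 1,2-bis(trimethylsilyloxy)ethane, C[Si](C)(C)OCCO[Si](C)(C)C
Why: Ozonolysis of the electron-rich 1,1-disubstituted alkene followed at once by silyl-transfer ketalisation (Me3SiOTf catalysis) converts C13 into a protected ketone, so that C14–H is neither allylic nor α to a free ketone in step 12 and the β-bromo ketone has no chance to lose HBr.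

Step 12
Reactants: 18 (6S,11R)-4-{[2-(2-bromoethyl)-1,3-dioxolan-2-yl]methyl}-11-{[tert-butyl(dimethyl)silyl]oxymethyl}-10,10-dimethyl-2-oxaspiro[5.5]undec-8-ene-3,7-dione
Product: 22 (6S,11R)-4-{[2-(2-bromoethyl)-1,3-dioxolan-2-yl]methyl}-11-{[tert-butyl(dimethyl)silyl]oxymethyl}-10,10-dimethyl-2-oxaspiro[5.5]undeca-4,8-diene-3,7-dione, via silyl ketene acetal 19 (not isolated), via selenide 20 (not isolated), via selenoxide 21 (not isolated)
Conditions: KN(SiMe3)2, Me3SiCl (present from the start), THF, −78 °C; PhSeBr, −78 °C; then 30% H2O2, pyridine, CH2Cl2, 0 °C → rt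
Reagents that add atoms: none
Why: α-Selenenylation of the lactone through its silyl ketene acetal (the internal Me3SiCl quench prevents the enolate from displacing the C11 bromide) and selenoxide syn-elimination install the C8=C9 double bond, elimination going to the ring C9–H to give the conjugated endocyclic lactone as is usual for α-alkyl-α-selenyl lactones with an unactivated side chain.

Step 13
Reactants: 22 (6S,11R)-4-{[2-(2-bromoethyl)-1,3-dioxolan-2-yl]methyl}-11-{[tert-butyl(dimethyl)silyl]oxymethyl}-10,10-dimethyl-2-oxaspiro[5.5]undeca-4,8-diene-3,7-dione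
Product: 23 tricyclic ketal lactone (rings A, B and C; C13 ethylene ketal; H8 and H9 cis; C11 cis to C1 across the lactone ring)
Conditions: (Me3Si)3SiH (1.5 equiv) and AIBN (0.3 equiv) by syringe pump, toluene (0.005 M), 90 °C
Reagents that add atoms: none
Why: 6-endo-trig radical cyclisation (intramolecular Giese addition): the nucleophilic primary C11 radical adds to C9, the β-carbon of the unsaturated lactone, in preference to 5-exo attack on the fully substituted α-carbon, on the face of C9 syn to the flat C1 carbonyl and anti to the bulkier C5 side of the spiro centre, and the resulting C8 radical should take hydrogen anti to the C9–C10 bond to give the cis-fused lactone.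

Step 14
Reactants: 23 tricyclic ketal lactone
Product: 24 tricyclic keto lactone (ring A enone spiro at C10 to the C7–O–C20 δ-lactone, which is cis-fused to the ring C cyclohexan-13-one)
Conditions: PPTS, acetone/H2O (10:1), 55 °C
Reagents that add atoms: water, O
Why: Mild acid-catalysed ketal hydrolysis releases the unhindered C13 ketone and leaves the primary silyl ether, the lactone and the enone intact.

Step 15
Reactants: 24 tricyclic keto lactone
Product: 25 C13 tertiary alcohol (13-hydroxy-13-isopropenyl; isopropenyl cis to C8–H and C9–H, hydroxyl cis to the C8–C7 and C9–C10 bonds)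
Conditions: CeCl3 (anhydrous, 3 equiv), isopropenylmagnesium bromide (2.5 equiv), THF, −78 °C; H2O quench at −78 °C
Reagents that add atoms: isopropenylmagnesium bromide, C=C(C)[Mg]Br
Why: Cerium-mediated 1,2-addition of the isopropenyl Grignard reagent (organocerium addition) takes place at the unhindered C13 ketone in preference to the lactone and to the conjugated C1 ketone flanked by the quaternary C10, and the reagent should enter equatorially, opposite the axial C8–C7 bond of the cis-fused lactone, which places the isopropenyl group cis to C8–H and C9–H as required for ring D, the cold quench preventing translactonisation by the new alkoxide.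

Step 16
Reactants: 25 C13 tertiary alcohol
Product: 26 13-O-triethylsilyl ether of 25
Conditions: Et3SiOTf, 2,6-lutidine, CH2Cl2, −78 → 0 °C
Reagents that add atoms: triethylsilyl trifluoromethanesulfonate, CC[Si](CC)(CC)OS(=O)(=O)C(F)(F)F
Why: Silylation of the hindered tertiary alcohol with the silyl triflate (silyl ether protection) removes the only acidic proton before enolisation and keeps the allylic oxygen from binding palladium in step 18.

Step 17
Reactants: 26 13-O-triethylsilyl ether
Product: 27 lactone tert-butyldimethylsilyl ketene acetal (C8=C7(OSi)–O–C20) carrying the C13 isopropenyl group cis to C9–H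
Conditions: KN(SiMe3)2 (1.5 equiv), TBSCl (2 equiv), THF/DMPU, −78 °C
Reagents that add atoms: tert-butyldimethylsilyl chloride, CC(C)(C)[Si](C)(C)Cl
Why: O-Silylation of the potassium lactone enolate (silyl ketene acetal formation) is unambiguous because the lactone is the only enolisable carbonyl, the C1 ketone having no α- or γ-hydrogen (C10 and C4 quaternary, C2 vinylic).

Step 18
Reactants: 27 lactone silyl ketene acetal
Product: 28 tetracyclic lactone (rings A–D; bicyclo[3.2.1]octane with C16=C17 methylidene, 13-O-triethylsilyl, 6-O-tert-butyldimethylsilyl, ring A enone)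
Conditions: Pd(OAc)2 (1.0 equiv), AcOH (0.5 equiv), DMSO, air, 45 °C
Reagents that add atoms: none
Why: Divalent palladium (Pd(OAc)2) converts the silyl ketene acetal into a C8-bound palladium enolate with loss of the silyl group as its acetate, the isopropenyl alkene held on the same ring C face inserts into the C8–Pd bond so that C8 bonds to the terminal carbon C15, and the tertiary C16–Pd intermediate loses β-hydride from the methyl group to give the C16=C17 methylidene group and zerovalent palladium. The closest known reaction type is the Pd(OAc)2-mediated oxidative cyclisation (cycloalkenylation, a Saegusa-type process) of silyl enol ethers and lactone silyl ketene acetals onto pendant alkenes, which has been used to make bicyclo[3.2.1]octanes with quaternary bridgeheads. Ring D closes as a five-membered ring in the 5-endo-trig sense (both alkene carbons become ring atoms), which is feasible because the C–C bond forms by syn-carbopalladation inside the alkene-bound palladium enolate and not by direct enolate attack. The new quaternary stereocentre C8 is controlled by C13: C15 can reach C8 only across the one-carbon C14 link on the ring C face that carries the isopropenyl group, so the C15–C16 bridge ends up cis to C9–H and the lactone carbonyl stays cis to C10. The step needs carbopalladation to beat Saegusa-type β-hydride loss from C9 or C14 and protodesilylation, which the 1,3-diaxial proximity of the alkene and the AcOH/DMSO medium should secure, and it needs β-hydride loss towards C17 instead of C15, favoured because a double bond inside the two-carbon bridge is strained. The ring A enone is a spectator because C1 has no enolisable hydrogen and its electron-poor, hindered C2=C3 bond cannot be reached by C8 through the spiro lactone ring.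

Step 19
Reactants: 28 tetracyclic lactone
Product: 29 C15 allylic alcohol of 28 (either C15 epimer)
Conditions: SeO2 (0.5 equiv), t-BuOOH (3 equiv), CH2Cl2, rt
Reagents that add atoms: selenium dioxide, O=[Se]=O (reoxidised by tert-butyl hydroperoxide, CC(C)(C)OO)
Why: Allylic oxidation with SeO2/t-BuOOH (Riley oxidation, ene reaction then [2,3]-sigmatropic shift) hydroxylates C15, the only hydrogen-bearing allylic position of the C16=C17 methylidene group, while the ring A enone offers no allylic hydrogen.

Step 20
Reactants: 29 C15 allylic alcohol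
Product: 30 16-methylidene-15-ketone (ring D exocyclic enone; silyl ethers at C6 and C13)
Conditions: Dess–Martin periodinane, NaHCO3, CH2Cl2, rt
Reagents that add atoms: none
Why: Dess–Martin oxidation of the secondary allylic alcohol, the only free hydroxyl group, gives the α-methylidene cyclopentanone of ring D.

Step 21
Reactants: 30 16-methylidene-15-ketone
Product: 31 bis-silyl ether of the target (16R methyl, endo on the two-carbon bridge)
Conditions: [(Ph3P)CuH]6 (0.3 equiv), benzene/THF, H2O (5 equiv), 0 °C → rt; aq. NH4Cl
Reagents that add atoms: none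
Why: Copper hydride conjugate reduction delivers hydride to the unhindered terminal carbon C17 of the ring D enone much faster than to C3 of the ring A enone (a neopentyl β-carbon next to C4), and kinetic protonation of the copper enolate by water on the open exo face of the two-carbon bridge, the face of the C13 oxygen, places the C16 methyl group endo (16R).

Step 22
Reactants: 31 bis-silyl ether of the target
Product: 32 target CNP0533761.1, (5R,8S,9S,10S,13S,16R)-6,13-dihydroxy-1,15-dioxo-6,7-secokaur-2-en-7,20-olide
Conditions: HF·pyridine, pyridine/THF, 0 °C → rt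
Reagents that add atoms: none
Why: Fluoride-mediated desilylation with HF·pyridine removes the tertiary triethylsilyl and primary tert-butyldimethylsilyl ethers under mildly acidic conditions that avoid retro-aldol cleavage of the C13-hydroxy C15-ketone and epimerisation at C16, giving the target.

**Compound list**

1 | 4,4-dimethylcyclohex-2-en-1-one | CC1(C)CCC(=O)C=C1 | starting material
2 | 4,4-dimethylcyclohexa-2,5-dien-1-one | CC1(C)C=CC(=O)C=C1 | intermediate
3 | (R)-5-ethenyl-4,4-dimethylcyclohex-2-en-1-one | O=C1C=CC(C)(C)[C@@H](C=C)C1 | intermediate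
4 | ozonide of 3, (5S)-4,4-dimethyl-5-(1,2,4-trioxolan-3-yl)cyclohex-2-en-1-one (both epimers at the trioxolane carbon) | O=C1C=CC(C)(C)[C@@H](C2OCOO2)C1 | intermediate
5 | (S)-2,2-dimethyl-5-oxocyclohex-3-ene-1-carbaldehyde | O=C1C=CC(C)(C)[C@@H](C=O)C1 | intermediate
6 | (S)-5-(hydroxymethyl)-4,4-dimethylcyclohex-2-en-1-one | O=C1C=CC(C)(C)[C@@H](CO)C1 | intermediate
7 | (S)-5-{[tert-butyl(dimethyl)silyl]oxymethyl}-4,4-dimethylcyclohex-2-en-1-one | O=C1C=CC(C)(C)[C@@H](CO[Si](C)(C)C(C)(C)C)C1 | intermediate
8 | (5R,6Z)-5-{[tert-butyl(dimethyl)silyl]oxymethyl}-6-(hydroxymethylidene)-4,4-dimethylcyclohex-2-en-1-one | O/C=C1\C(=O)C=CC(C)(C)[C@H]1CO[Si](C)(C)C(C)(C)C | intermediate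
9 | methyl 3-[(1S,6R)-6-{[tert-butyl(dimethyl)silyl]oxymethyl}-1-formyl-5,5-dimethyl-2-oxocyclohex-3-en-1-yl]propanoate (C20 formyl cis, C9 chain trans to C6) | COC(=O)CC[C@]1(C=O)C(=O)C=CC(C)(C)[C@H]1CO[Si](C)(C)C(C)(C)C | intermediate
10 | methyl 3-[(1S,6R)-6-{[tert-butyl(dimethyl)silyl]oxymethyl}-1-(hydroxymethyl)-5,5-dimethyl-2-oxocyclohex-3-en-1-yl]propanoate | COC(=O)CC[C@]1(CO)C(=O)C=CC(C)(C)[C@H]1CO[Si](C)(C)C(C)(C)C | intermediate
11 | (6S,11R)-11-{[tert-butyl(dimethyl)silyl]oxymethyl}-10,10-dimethyl-2-oxaspiro[5.5]undec-8-ene-3,7-dione | O=C1CC[C@]2(CO1)C(=O)C=CC(C)(C)[C@H]2CO[Si](C)(C)C(C)(C)C | intermediate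
12 | dimethyl itaconate (dimethyl 2-methylidenebutanedioate) | COC(=O)CC(=C)C(=O)OC | starting material
13 | 2-methylidenebutane-1,4-diol | OCCC(=C)CO | intermediate
14 | 4-bromo-2-(bromomethyl)but-1-ene | BrCCC(=C)CBr | intermediate
15 | (6S,11R)-4-(4-bromo-2-methylidenebutyl)-11-{[tert-butyl(dimethyl)silyl]oxymethyl}-10,10-dimethyl-2-oxaspiro[5.5]undec-8-ene-3,7-dione (C8 epimers) | BrCCC(=C)CC1C[C@]2(COC1=O)C(=O)C=CC(C)(C)[C@H]2CO[Si](C)(C)C(C)(C)C | intermediate
16 | ozonide of 15 (C13 as a 3,3-disubstituted 1,2,4-trioxolane; C8 and C13 epimers) | BrCCC1(OCOO1)CC2C[C@]3(COC2=O)C(=O)C=CC(C)(C)[C@H]3CO[Si](C)(C)C(C)(C)C | intermediate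
17 | (6S,11R)-4-(4-bromo-2-oxobutyl)-11-{[tert-butyl(dimethyl)silyl]oxymethyl}-10,10-dimethyl-2-oxaspiro[5.5]undec-8-ene-3,7-dione (C8 epimers) | BrCCC(=O)CC1C[C@]2(COC1=O)C(=O)C=CC(C)(C)[C@H]2CO[Si](C)(C)C(C)(C)C | intermediate
18 | (6S,11R)-4-{[2-(2-bromoethyl)-1,3-dioxolan-2-yl]methyl}-11-{[tert-butyl(dimethyl)silyl]oxymethyl}-10,10-dimethyl-2-oxaspiro[5.5]undec-8-ene-3,7-dione (C8 epimers) | BrCCC1(OCCO1)CC2C[C@]3(COC2=O)C(=O)C=CC(C)(C)[C@H]3CO[Si](C)(C)C(C)(C)C | intermediate
19 | trimethylsilyl ketene acetal of 18 (C8=C7(OSiMe3)–O–C20) | BrCCC1(OCCO1)CC2=C(O[Si](C)(C)C)OC[C@@]3(C2)C(=O)C=CC(C)(C)[C@H]3CO[Si](C)(C)C(C)(C)C | intermediate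
20 | C8 phenylselenide of 18 (C8 epimers) | BrCCC1(OCCO1)CC2([Se]c4ccccc4)C[C@]3(COC2=O)C(=O)C=CC(C)(C)[C@H]3CO[Si](C)(C)C(C)(C)C | intermediate
21 | selenoxide of 20 (epimers at C8 and Se) | BrCCC1(OCCO1)CC2([Se](=O)c4ccccc4)C[C@]3(COC2=O)C(=O)C=CC(C)(C)[C@H]3CO[Si](C)(C)C(C)(C)C | intermediate
22 | (6S,11R)-4-{[2-(2-bromoethyl)-1,3-dioxolan-2-yl]methyl}-11-{[tert-butyl(dimethyl)silyl]oxymethyl}-10,10-dimethyl-2-oxaspiro[5.5]undeca-4,8-diene-3,7-dione (C8=C9 unsaturated lactone) | BrCCC1(OCCO1)CC2=C[C@]3(COC2=O)C(=O)C=CC(C)(C)[C@H]3CO[Si](C)(C)C(C)(C)C | intermediate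
23 | tricyclic ketal lactone: C13 ethylene ketal of 24; H8 and H9 cis; C11 cis to C1 across the lactone ring; C6 and C20 cis on ring A | C1COC2(O1)CC[C@@H]3[C@H](C2)C(=O)OC[C@]34C(=O)C=CC(C)(C)[C@H]4CO[Si](C)(C)C(C)(C)C | intermediate
24 | tricyclic keto lactone: ring A 4,4-dimethylcyclohex-2-en-1-one with the C5 CH2OTBS arm, spiro at C10 to the C7–O–C20 δ-lactone, cis-fused (H8/H9 cis) to the ring C cyclohexan-13-one | O=C1CC[C@@H]2[C@H](C1)C(=O)OC[C@]23C(=O)C=CC(C)(C)[C@H]3CO[Si](C)(C)C(C)(C)C | intermediate
25 | C13 tertiary alcohol of 24: 13-hydroxy-13-isopropenyl, isopropenyl cis to C8–H and C9–H | CC(=C)[C@]1(O)CC[C@@H]2[C@H](C1)C(=O)OC[C@]23C(=O)C=CC(C)(C)[C@H]3CO[Si](C)(C)C(C)(C)C | intermediate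
26 | 13-O-triethylsilyl ether of 25 | CC(=C)[C@]1(O[Si](CC)(CC)CC)CC[C@@H]2[C@H](C1)C(=O)OC[C@]23C(=O)C=CC(C)(C)[C@H]3CO[Si](C)(C)C(C)(C)C | intermediate
27 | lactone tert-butyldimethylsilyl ketene acetal of 26 (C8=C7(OTBS)–O–C20; C13 isopropenyl cis to C9–H) | CC(=C)[C@]1(O[Si](CC)(CC)CC)CC[C@@H]2C(C1)=C(O[Si](C)(C)C(C)(C)C)OC[C@]23C(=O)C=CC(C)(C)[C@H]3CO[Si](C)(C)C(C)(C)C | intermediate
28 | tetracyclic lactone: 16-methylidene bicyclo[3.2.1]octane (rings C/D) with C8 quaternary, 13-O-triethylsilyl, 6-O-tert-butyldimethylsilyl, ring A enone, 7,20-lactone | C=C1C[C@]23C[C@@]1(O[Si](CC)(CC)CC)CC[C@H]2[C@]1(COC3=O)C(=O)C=CC(C)(C)[C@H]1CO[Si](C)(C)C(C)(C)C | intermediate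
29 | C15 allylic alcohol of 28 (either C15 epimer) | C=C1C(O)[C@]23C[C@@]1(O[Si](CC)(CC)CC)CC[C@H]2[C@]1(COC3=O)C(=O)C=CC(C)(C)[C@H]1CO[Si](C)(C)C(C)(C)C | intermediate
30 | 16-methylidene-15-ketone (ring D exocyclic enone) with both silyl ethers | C=C1C(=O)[C@]23C[C@@]1(O[Si](CC)(CC)CC)CC[C@H]2[C@]1(COC3=O)C(=O)C=CC(C)(C)[C@H]1CO[Si](C)(C)C(C)(C)C | intermediate
31 | 6-O-tert-butyldimethylsilyl-13-O-triethylsilyl ether of the target (16R methyl) | C[C@H]1C(=O)[C@]23C[C@@]1(O[Si](CC)(CC)CC)CC[C@H]2[C@]1(COC3=O)C(=O)C=CC(C)(C)[C@H]1CO[Si](C)(C)C(C)(C)C | intermediate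
32 | CNP0533761.1, (5R,8S,9S,10S,13S,16R)-6,13-dihydroxy-1,15-dioxo-6,7-secokaur-2-en-7,20-olide | C[C@H]1C(=O)[C@]23C[C@@]1(O)CC[C@H]2[C@]1(COC3=O)C(=O)C=CC(C)(C)[C@H]1CO | target

**Step count**

Total step count: 22. Longest linear sequence: 20 steps (steps 1–7 and 10–22 from compound 1); the two-step preparation of 14 (steps 8–9) runs in parallel.

**Steps most likely to fail**

Step 13 (radical closure of ring C). The primary C11 radical may be reduced before it reaches the hindered C9, or it may add on the wrong face of C9. Fallback: setting out from 22, a Kornblum-type oxidation (AgBF4, DMSO; then Et3N) would turn the primary bromide into the C11 aldehyde F1. SmI2 with t-BuOH in THF at −78 °C would then form the C11 ketyl, which adds to C9 in a ketyl–olefin cyclisation to give the C11-hydroxy tricyclic ketal lactone F2; an aldehyde is reduced much faster than the hindered enone, and a ketyl is a more nucleophilic and longer-lived radical than the alkyl radical. Thiocarbonyldiimidazole/DMAP would convert F2 into its imidazolyl thiocarbonate F3, and Barton–McCombie deoxygenation (Bu3SnH, AIBN, toluene, 90 °C) would remove the C11 oxygen and return to the route at 23.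

Step 2 (desymmetrising vinyl addition). A second vinyl group may add to the remaining enone arm, or enantioselection at the neopentyl β-carbon may be poor. Fallback: setting out from 2, an organocatalytic asymmetric Michael addition of nitromethane (9-amino-9-deoxy-epi-cinchona primary amine with an acid co-catalyst, iminium activation) would give (S)-4,4-dimethyl-5-(nitromethyl)cyclohex-2-en-1-one F4. A Nef reaction (NaOMe, MeOH; then buffered aqueous TiCl3) would convert the nitromethyl group into the formyl group, returning to the route at aldehyde 5, which is reduced as in step 3.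

Step 21 (reduction of the ring D enone). Chemoselectivity between the two enones may be lost, or protonation and epimerisation at C16 may give the wrong methyl configuration. Fallback: setting out from 30, desilylation first (HF·pyridine, pyridine/THF) would give the 16-methylidene diol F5. Hydroxyl-directed hydrogenation with [Ir(cod)(PCy3)(py)]PF6 (5 mol %) and H2 (1 atm) in CH2Cl2 would then use the free allylic C13 hydroxyl group, which sits on the exo face of ring D, to deliver hydrogen to C16=C17 from that face and only to that alkene, arriving directly at 32.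

**Further compounds**

F1 | step 13 | C11 aldehyde of the unsaturated ketal lactone (the CH2Br of 22 replaced by CHO) | O=CCC1(OCCO1)CC2=C[C@]3(COC2=O)C(=O)C=CC(C)(C)[C@H]3CO[Si](C)(C)C(C)(C)C
F2 | step 13 | C11-hydroxy tricyclic ketal lactone (11-hydroxy derivative of 23, C11 epimers) | C1COC2(O1)CC(O)[C@@H]3[C@H](C2)C(=O)OC[C@]34C(=O)C=CC(C)(C)[C@H]4CO[Si](C)(C)C(C)(C)C
F3 | step 13 | imidazol-1-yl thiocarbonate of F2 at the C11 oxygen | C1COC2(O1)CC(OC(=S)n5ccnc5)[C@@H]3[C@H](C2)C(=O)OC[C@]34C(=O)C=CC(C)(C)[C@H]4CO[Si](C)(C)C(C)(C)C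
F4 | step 2 | (S)-4,4-dimethyl-5-(nitromethyl)cyclohex-2-en-1-one | O=C1C=CC(C)(C)[C@@H](C[N+](=O)[O-])C1
F5 | step 21 | 16-methylidene analogue of the target (desilylated 30) | C=C1C(=O)[C@]23C[C@@]1(O)CC[C@H]2[C@]1(COC3=O)C(=O)C=CC(C)(C)[C@H]1CO
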